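Rings A and C of the target, with the (2S) carbon C2, the C4 ketone and the 5- and 7-hydroxyls, are exactly those of natural (S)-naringenin; only ring B differs, by a 4'-O-methyl group flanked by prenyl groups on C3' and C5'. The strategy rests on this feature.
Last disconnection: the 7-hydroxyl is carried as its pivalate and released at the end.
Key disconnection: both ring B aryl–CH2 bonds (C3'–CH2 and C5'–CH2) are cut together, back to a 3',5'-diiodo-4'-methoxyflavanone and two molecules of a prenylstannane (twofold Stille coupling).
The diiodide comes from naringenin by 7-O-pivaloylation, ortho,ortho-diiodination of the free ring B phenol and neutral O-methylation of that phenol.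
Ring order: no ring is formed; rings A, B and C and the C2 stereocenter are taken intact from the chiral pool.

Key step: step 4

Assumption: (S)-naringenin is bought in high enantiomeric purity (to be confirmed by chiral HPLC), because C2 is never re-formed and the target can be no purer than this lot.

Step 1
Reactants: 1 (S)-naringenin
Product: 2 (S)-7-O-pivaloylnaringenin [(2S)-5-hydroxy-2-(4-hydroxyphenyl)-4-oxochroman-7-yl pivalate]
Conditions: PivCl (1.05 equiv), Et3N (1.1 equiv), THF, −20 to 0 °C; aq. citric acid quench
Reagents that add atoms: pivaloyl chloride, CC(C)(C)C(Cl)=O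
Why: Regioselective O-acylation of the most acidic phenol: one equivalent of Et3N ionizes mainly the 7-OH (a vinylogous acid conjugated to the C4 carbonyl), whose phenoxide should take the bulky acyl chloride, while the less acidic 4'-OH reacts more slowly and the hydrogen-bonded 5-OH not at all; C2 is not involved.

Step 2
Reactants: 2 (S)-7-O-pivaloylnaringenin
Product: 4 (S)-3',5'-diiodo-7-O-pivaloylnaringenin, via 3'-monoiodide 3 (not isolated)
Conditions: I2 (2.05 equiv), morpholine (4.2 equiv), CH2Cl2, 0 °C; aq. Na2S2O3 / citric acid work-up
Reagents that add atoms: iodine, [I][I]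
Why: Amine–iodine ortho-iodination of a phenol (electrophilic aromatic substitution through the amine-paired phenoxide by the morpholine–iodine complex): in CH2Cl2 only the free 4'-OH of ring B pairs with morpholine and both of its ortho positions (C3', C5') are open, whereas the 5-OH stays locked in its hydrogen bond to the C4 carbonyl and ring A is deactivated and flanked at C6 and C8 by the pivaloyloxy group, so two equivalents of iodine should stop at the 3',5'-diiodide without touching C2.

Step 3
Reactants: 4 (S)-3',5'-diiodo-7-O-pivaloylnaringenin
Product: 5 (S)-5-hydroxy-3',5'-diiodo-4'-methoxy-7-pivaloyloxyflavanone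
Conditions: TMSCHN2 (2 M in hexanes, 1.5 equiv), toluene–MeOH 4:1, 0 °C to rt; AcOH quench
Reagents that add atoms: trimethylsilyldiazomethane, C[Si](C)(C)C=[N+]=[N-]
Why: Diazoalkane O-methylation is governed by phenol acidity, so the 2,6-diiodophenol of ring B, far more acidic than the chelated 5-OH that classically resists diazomethane, should be methylated alone under neutral conditions that leave the pivalate and C2 untouched.

Step 4
Reactants: 5 (S)-5-hydroxy-3',5'-diiodo-4'-methoxy-7-pivaloyloxyflavanone; 6 tributyl(3-methylbut-2-enyl)stannane (3 equiv)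
Product: 8 (S)-5-hydroxy-4'-methoxy-7-pivaloyloxy-3',5'-diprenylflavanone, via monoprenyl monoiodide 7 (not isolated)
Conditions: Pd(PPh3)4 (10 mol%), degassed amine-free DMF, 85 °C, dark
Reagents that add atoms: none
Why: Twofold Stille allylic cross-coupling: zerovalent palladium inserts into each C–I bond of 5, the prenyl group passes from tin to palladium with loss of Bu3SnI, and reductive elimination forms first one and then the other aryl–CH2 bond (C3'–CH2, C5'–CH2) through monoiodide 7. The closest known reaction type is the Pd(PPh3)4-mediated coupling of aryl iodides, iodoflavonoids among them, with allyl- and prenyltributylstannanes. No ring is closed and no stereocenter is created; C2 is only carried through, which the neutral, base-free medium should allow. The selectivity needed is linear (α) over 1,1-dimethylallyl (γ) attachment: the aryl(allyl)palladium intermediate equilibrates through its η3 form and, bearing PPh3 and an aryl group crowded by the 4'-methoxy group, should sit and reductively eliminate at the unhindered CH2 terminus. Chemoselectivity rests on the two C–I bonds being the only sites open to oxidative addition, since the aryl pivalate, the chelated 5-OH and the ketone are inert to zerovalent palladium under these conditions.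

Step 5
Reactants: 8 (S)-5-hydroxy-4'-methoxy-7-pivaloyloxy-3',5'-diprenylflavanone
Product: 9 4'-O-methylabyssinone V [(2S)-5,7-dihydroxy-2-[4-methoxy-3,5-bis(3-methylbut-2-enyl)phenyl]chroman-4-one]
Conditions: NH3 (7 M in MeOH), THF, 0 °C to rt; aq. citric acid work-up
Reagents that add atoms: none
Why: Ammonolysis of an aryl ester with a good leaving group (the acidic, carbonyl-conjugated 7-phenoxide) should run at low temperature, and once the 7-phenoxide is formed it disfavors the base-induced retro-oxa-Michael opening of ring C, so the S configuration at C2 and the two prenyl groups should survive.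

Compound list
1 | (S)-naringenin | O=C1C[C@@H](c2ccc(O)cc2)Oc2cc(O)cc(O)c21 | starting material
2 | (S)-7-O-pivaloylnaringenin | Oc1ccc([C@@H]2CC(=O)c3c(O)cc(OC(=O)C(C)(C)C)cc3O2)cc1 | intermediate
3 | (S)-3'-iodo-7-O-pivaloylnaringenin | Oc1ccc([C@@H]2CC(=O)c3c(O)cc(OC(=O)C(C)(C)C)cc3O2)cc1I | intermediate
4 | (S)-3',5'-diiodo-7-O-pivaloylnaringenin | Oc1c(I)cc([C@@H]2CC(=O)c3c(O)cc(OC(=O)C(C)(C)C)cc3O2)cc1I | intermediate
5 | (S)-5-hydroxy-3',5'-diiodo-4'-methoxy-7-pivaloyloxyflavanone | COc1c(I)cc([C@@H]2CC(=O)c3c(O)cc(OC(=O)C(C)(C)C)cc3O2)cc1I | intermediate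
6 | tributyl(3-methylbut-2-enyl)stannane | CC(C)=CC[Sn](CCCC)(CCCC)CCCC | starting material
7 | (S)-5-hydroxy-3'-iodo-4'-methoxy-5'-prenyl-7-pivaloyloxyflavanone | COc1c(I)cc([C@@H]2CC(=O)c3c(O)cc(OC(=O)C(C)(C)C)cc3O2)cc1CC=C(C)C | intermediate
8 | (S)-5-hydroxy-4'-methoxy-7-pivaloyloxy-3',5'-diprenylflavanone | COc1c(CC=C(C)C)cc([C@@H]2CC(=O)c3c(O)cc(OC(=O)C(C)(C)C)cc3O2)cc1CC=C(C)C | intermediate
9 | 4'-O-methylabyssinone V | COc1c(CC=C(C)C)cc([C@@H]2CC(=O)c3c(O)cc(O)cc3O2)cc1CC=C(C)C | target

Total step count: 5. Longest linear sequence: 5 steps (1 to 9).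

Steps most likely to fail

Step 2. Site selectivity may be lost: the chelated 5-phenol still activates C6 and C8, so iodination could spill onto ring A. The free amine could also aminolyse the pivalate or start reversible opening of ring C. The fallback runs from 2 back to 4 and masks ring A instead of relying on its lower reactivity. BF3·OEt2 in CH2Cl2 at rt should convert 2 into the 5-O,4-O-difluoroboron chelate of 7-O-pivaloylnaringenin F1, in which ring A has no free phenol and is strongly electron-poor. N-Iodosuccinimide (2.1 equiv) with catalytic CF3CO2H in MeCN, a base-free iodination, should then iodinate only the phenol ring to give the 3',5'-diiodo difluoroboron chelate F2. Aqueous NaOAc in THF–MeOH at 40 °C should hydrolyse the boron chelate and return 4.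

Step 4. The allyl transfer may leak regiochemically, placing a 1,1-dimethylallyl group instead of a prenyl group at one or both positions. The sequence may also stall after the first coupling with hydrodeiodination of 7, or palladium hydride may shift the new double bonds into conjugation. The fallback runs from 5 back to 8 and makes the same two aryl–CH2 bonds with a symmetric allyl group. Allyltributylstannane with Pd(PPh3)4 in DMF at 85 °C, where the two allyl termini are identical, should give the 3',5'-diallyl flavanone F3. Twofold olefin cross-metathesis with excess 2-methyl-2-butene and second-generation Grubbs catalyst RuCl2(=CHPh)(PCy3)(SIMes) in CH2Cl2 at 40 °C should then turn each allyl group into a prenyl group and deliver 8.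

Step 1. The acylation may discriminate incompletely between the 7-OH and the 4'-OH, giving 4'-ester and diester that are hard to separate. The fallback runs from 1 back to 2 and fixes the acylation site by a silyl relay. TBSCl (2.3 equiv) and imidazole in DMF should silylate both free phenols to 4',7-bis-O-TBS-naringenin F4, with the chelated 5-OH untouched. Catalytic K2CO3 in MeOH at 0 °C should cleave only the silyl ether of the acidic ring A phenol, giving 4'-O-TBS-naringenin F5. PivCl and Et3N then have only the 7-OH to acylate, giving 4'-O-TBS-7-O-pivaloylnaringenin F6. HF·pyridine in THF at 0 °C removes the silyl ether and returns 2.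

Further compounds
F1 | step 2 | 5-O,4-O-difluoroboron chelate of (S)-7-O-pivaloylnaringenin | Oc1ccc([C@@H]2CC3=[O+][B-](F)(F)Oc4cc(OC(=O)C(C)(C)C)cc(O2)c34)cc1
F2 | step 2 | 5-O,4-O-difluoroboron chelate of (S)-3',5'-diiodo-7-O-pivaloylnaringenin | Oc1c(I)cc([C@@H]2CC3=[O+][B-](F)(F)Oc4cc(OC(=O)C(C)(C)C)cc(O2)c34)cc1I
F3 | step 4 | (S)-3',5'-diallyl-5-hydroxy-4'-methoxy-7-pivaloyloxyflavanone | COc1c(CC=C)cc([C@@H]2CC(=O)c3c(O)cc(OC(=O)C(C)(C)C)cc3O2)cc1CC=C
F4 | step 1 | (S)-4',7-bis-O-(tert-butyldimethylsilyl)naringenin | CC(C)(C)[Si](C)(C)Oc1ccc([C@@H]2CC(=O)c3c(O)cc(O[Si](C)(C)C(C)(C)C)cc3O2)cc1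
F5 | step 1 | (S)-4'-O-(tert-butyldimethylsilyl)naringenin | CC(C)(C)[Si](C)(C)Oc1ccc([C@@H]2CC(=O)c3c(O)cc(O)cc3O2)cc1
F6 | step 1 | (S)-4'-O-(tert-butyldimethylsilyl)-7-O-pivaloylnaringenin | CC(C)(C)[Si](C)(C)Oc1ccc([C@@H]2CC(=O)c3c(O)cc(OC(=O)C(C)(C)C)cc3O2)cc1
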